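**Plan**

1. Retrosynthetic cuts: the eight aryl methyl ethers; the bond from the diarylmethine carbon of the eight-membered ring to the resorcinol ring on benzofuran C3 (Friedel–Crafts); that methine's bond to its 4-methoxyphenyl group (Grignard addition to an aldehyde); the indane C3–C3a bond, moved back to C4–C4a of a 1,2-dihydronaphthalene (reverse of a 1,2-aryl shift); the two aryl bonds at C1 and C2 of that ring (Suzuki coupling, ketone α-arylation); the C2–C3 bond of the dihydrobenzofuran (carbene C–H insertion).
2. Enabling feature: the indane carries cis aryl groups on C1 and C2 and, on C3, the exocyclic methine carbon trans to the C2 aryl. A cis-1,2-diaryl-1,2-dihydronaphthalene already holds this pattern: attack at C3 of its C3=C4 alkene anti to the aryl groups and shift of the fused arene carbon C4a from C4 to C3 turns C3 into indane C3 and C4 into the exocyclic carbon.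
3. Forward order: the dihydrobenzofuran bromide (steps 1–7) and a 4-silyloxy tetralone (steps 8–10) are joined, the six-membered ring is taken to the cis-diaryl dihydronaphthalene (steps 11–16) and contracted to the indane (step 17); the eight-membered ring is closed last (steps 18–20), then demethylation (step 21).
4. Stereochemistry: benzofuran C3 comes from a chiral dirhodium carboxylate (C2 is then equilibrated to trans). The tetralone carbinol comes from asymmetric transfer hydrogenation and is relayed to the two aryl-bearing carbons by hydroxyl-directed hydrogenation. Indane C3 is set by inversion in the aryl shift, and the last methine in the ring closure.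

Key step: step 17

Assumption: Rh2(PTAD)4, dirhodium tetrakis[(1-adamantyl)(phthalimido)acetate], is used as the enantiomer that gives the (3R) dihydrobenzofuran; compounds 1, 3, 5, 12, 18 and 26 are taken as purchasable (5 and 26 as THF solutions).

Abbreviation: Ar* = (2R,3R)-3-(3,5-dimethoxyphenyl)-6-methoxy-2-(4-methoxyphenyl)-2,3-dihydro-1-benzofuran-4-yl. For indanes 24, 25 and 27, C1 bears the 4-methoxyphenyl group, C2 bears Ar* and C3 bears the exocyclic carbon.

**Step 1**
Reactants: 1 2-bromo-4,6-dimethoxybenzaldehyde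
Product: 2 2-bromo-6-hydroxy-4-methoxybenzaldehyde
Conditions: BCl3 (1.2 equiv), CH2Cl2, −78 → 0 °C; H2O
Reagents that add atoms: none
Why: Chelation-directed Lewis acid demethylation, in which BCl3 is held between the formyl oxygen and the ortho methoxy oxygen and cleaves only that ether, the para methoxy group and the aryl bromide being inert.

**Step 2**
Reactants: 2 2-bromo-6-hydroxy-4-methoxybenzaldehyde; 3 4-methoxybenzyl chloride
Product: 4 2-bromo-4-methoxy-6-[(4-methoxybenzyl)oxy]benzaldehyde
Conditions: K2CO3, Bu4NI (cat.), DMF, 60 °C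
Reagents that add atoms: 4-methoxybenzyl chloride (3), COc1ccc(CCl)cc1
Why: Williamson ether synthesis of the phenoxide with a reactive benzylic chloride; the benzylic CH2 installed here is the carbon that becomes C2 of the dihydrobenzofuran.

**Step 3**
Reactants: 4 2-bromo-4-methoxy-6-[(4-methoxybenzyl)oxy]benzaldehyde; 5 (3,5-dimethoxyphenyl)magnesium bromide
Product: 6 rac-{2-bromo-4-methoxy-6-[(4-methoxybenzyl)oxy]phenyl}(3,5-dimethoxyphenyl)methanol
Conditions: THF, −78 → 0 °C; aq. NH4Cl
Reagents that add atoms: (3,5-dimethoxyphenyl)magnesium bromide (5), COc1cc(OC)cc([Mg]Br)c1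
Why: Grignard addition to the aldehyde, fast at low temperature where the aryl bromide does not undergo halogen–magnesium exchange; the racemic carbinol centre is erased in step 4.

**Step 4**
Reactants: 6 rac-diarylmethanol
Product: 7 {2-bromo-4-methoxy-6-[(4-methoxybenzyl)oxy]phenyl}(3,5-dimethoxyphenyl)methanone
Conditions: Dess–Martin periodinane, NaHCO3, CH2Cl2, rt
Reagents that add atoms: none
Why: Dess–Martin oxidation of the hindered diarylmethanol under buffered, neutral conditions that spare the 4-methoxybenzyl ether.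

**Step 5**
Reactants: 7 diaryl ketone
Product: 8 hydrazone of 7 (E/Z mixture)
Conditions: N2H4·H2O (20 equiv), AcOH (cat.), n-BuOH, 110 °C, sealed tube
Reagents that add atoms: hydrazine (as hydrate), NN
Why: Condensation of the ketone with hydrazine to the N-unsubstituted hydrazone, driven by excess reagent and heat because the carbonyl group is flanked by two ortho substituents; the electron-rich aryl bromide should not be displaced.

**Step 6**
Reactants: 8 hydrazone of 7
Product: 10 (2S,3R)-4-bromo-3-(3,5-dimethoxyphenyl)-6-methoxy-2-(4-methoxyphenyl)-2,3-dihydro-1-benzofuran (2,3-cis), via diaryldiazomethane 9 (not isolated)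
Conditions: MnO2, CH2Cl2, 0 °C, filtration; Rh2(PTAD)4 (1 mol %, the enantiomer that delivers 10), CH2Cl2, 0 °C → rt
Reagents that add atoms: none
Why: Oxidation of the hydrazone by MnO2 to the diaryldiazomethane and dirhodium-catalysed intramolecular C–H insertion of the donor/donor carbene into the benzylic ether C–H (five-membered ring); the chiral carboxylate ligands set C3 as R and the concerted insertion gives the 2,3-cis isomer.

**Step 7**
Reactants: 10 cis-dihydrobenzofuran
Product: 11 (2R,3R)-4-bromo-3-(3,5-dimethoxyphenyl)-6-methoxy-2-(4-methoxyphenyl)-2,3-dihydro-1-benzofuran (2,3-trans)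
Conditions: CF3CO2H, CH2Cl2, 0 °C
Reagents that add atoms: none
Why: Acid-promoted epimerization at C2, in which reversible ionization of the C2–O bond to the 4-methoxybenzyl cation and reclosure by the phenol should lead to the more stable trans isomer while C3 is not involved, the low temperature limiting proton loss from the cation.

**Step 8**
Reactants: 12 5,7-dimethoxy-3,4-dihydronaphthalen-1(2H)-one
Product: 13 (1S)-5,7-dimethoxy-1,2,3,4-tetrahydronaphthalen-1-ol
Conditions: RuCl[(S,S)-TsDPEN](p-cymene) (1 mol %), HCO2H/Et3N (5:2), 30 °C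
Reagents that add atoms: none
Why: Noyori–Ikariya asymmetric transfer hydrogenation of an aryl alkyl ketone, in which the (S,S)-catalyst delivers hydride to give the (S)-carbinol.

**Step 9**
Reactants: 13 (1S)-tetralol
Product: 14 triisopropyl{[(1S)-5,7-dimethoxy-1,2,3,4-tetrahydronaphthalen-1-yl]oxy}silane
Conditions: iPr3SiOTf, 2,6-lutidine, CH2Cl2, 0 °C
Reagents that add atoms: triisopropylsilyl trifluoromethanesulfonate, CC(C)[Si](C(C)C)(C(C)C)OS(=O)(=O)C(F)(F)F
Why: Silylation of the secondary benzylic alcohol with a silyl triflate and a hindered base; the bulky silyl ether is chosen to withstand the oxidant, the strong bases and the couplings of steps 10–13.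

**Step 10**
Reactants: 14 silyl ether
Product: 15 (4S)-6,8-dimethoxy-4-[(triisopropylsilyl)oxy]-3,4-dihydronaphthalen-1(2H)-one
Conditions: DDQ (2.5 equiv), 1,4-dioxane/H2O, rt
Reagents that add atoms: water, O
Why: Benzylic oxidation by DDQ in wet solvent: hydride is abstracted only from the CH2 on the ring carbon that is ortho and para to the methoxy groups, water traps the cation and the alcohol is oxidized on to the ketone, whereas the silyloxy-bearing benzylic carbon sits meta to both methoxy groups and should be left alone.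

**Step 11**
Reactants: 15 silyloxy tetralone; 11 trans-dihydrobenzofuran bromide
Product: 16 (4S)-2-Ar*-6,8-dimethoxy-4-[(triisopropylsilyl)oxy]-3,4-dihydronaphthalen-1(2H)-one (both C2 epimers)
Conditions: Pd2(dba)3 (2.5 mol %), XPhos (6 mol %), NaOtBu, toluene, 80 °C
Reagents that add atoms: bromide 11, Brc1cc(OC)cc2O[C@@H](c3ccc(OC)cc3)[C@H](c3cc(OC)cc(OC)c3)c12
Why: Palladium-catalysed α-arylation of the ketone enolate (Buchwald–Hartwig type) with a bulky biaryl phosphine for the ortho-substituted bromide; only C2 carries α-hydrogens, and its configuration is irrelevant because it becomes sp2 in step 12.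

**Step 12**
Reactants: 16 α-aryl tetralone
Product: 17 (4S)-6,8-dimethoxy-2-Ar*-4-[(triisopropylsilyl)oxy]-3,4-dihydronaphthalen-1-yl trifluoromethanesulfonate
Conditions: KN(SiMe3)2, THF, −78 °C; PhNTf2, −78 → 0 °C
Reagents that add atoms: N-phenylbis(trifluoromethanesulfonimide), O=S(=O)(N(c1ccccc1)S(=O)(=O)C(F)(F)F)C(F)(F)F
Why: Deprotonation of the acidic α-aryl ketone and O-sulfonylation of the potassium enolate gives the only possible enol triflate.

**Step 13**
Reactants: 17 enol triflate; 18 4-methoxyphenylboronic acid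
Product: 19 {[(1S)-5,7-dimethoxy-4-(4-methoxyphenyl)-3-Ar*-1,2-dihydronaphthalen-1-yl]oxy}triisopropylsilane
Conditions: Pd(OAc)2 (5 mol %), SPhos (10 mol %), K3PO4, toluene/H2O, 80 °C
Reagents that add atoms: 4-methoxyphenylboronic acid (18), COc1ccc(B(O)O)cc1
Why: Suzuki–Miyaura coupling of the enol triflate with the arylboronic acid, the electron-rich biaryl phosphine being chosen for coupling at the hindered, fully substituted alkene carbon.

**Step 14**
Reactants: 19 silyl ether
Product: 20 (1S)-5,7-dimethoxy-4-(4-methoxyphenyl)-3-Ar*-1,2-dihydronaphthalen-1-ol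
Conditions: Bu4NF, THF, rt
Reagents that add atoms: none
Why: Fluoride cleavage of the silyl ether under non-acidic conditions, which avoids dehydration of the benzylic alcohol to the naphthalene.

**Step 15**
Reactants: 20 homoallylic alcohol
Product: 21 (1S,3S,4R)-5,7-dimethoxy-4-(4-methoxyphenyl)-3-Ar*-1,2,3,4-tetrahydronaphthalen-1-ol (aryl groups cis to each other, trans to OH)
Conditions: [Ir(cod)(PCy3)(py)]PF6 (10 mol %), H2 (50 bar), CH2Cl2, rt
Reagents that add atoms: none
Why: Hydroxyl-directed hydrogenation with a cationic iridium catalyst of the kind that reduces tetrasubstituted alkenes: the homoallylic hydroxyl group binds iridium and both hydrogen atoms are delivered to its face, so the two aryl groups end cis to each other and trans to OH (C3 S and C4 R).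

**Step 16**
Reactants: 21 cis-diaryl tetralol
Product: 22 (1R,2S)-6,8-dimethoxy-1-(4-methoxyphenyl)-2-Ar*-1,2-dihydronaphthalene
Conditions: Burgess reagent (Et3N+SO2N−CO2Me), toluene, 70 °C
Reagents that add atoms: none
Why: Burgess dehydration (syn elimination of the sulfamate ester) towards the only β-hydrogens, at C2 of 21, should give the styrene-type C3=C4 alkene without acid and without touching the two aryl-bearing stereocenters.

**Step 17**
Reactants: 22 cis-1,2-diaryl-1,2-dihydronaphthalene
Product: 24 (1R,2R,3S)-3-(dimethoxymethyl)-5,7-dimethoxy-1-(4-methoxyphenyl)-2-Ar*-indane, via trans-methoxy-λ3-iodane adduct 23 (not isolated)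
Conditions: PhI(OH)OTs (1.2 equiv), MeOH/CH2Cl2, 0 °C → rt; aq. NaHCO3
Reagents that add atoms: methanol, CO
Why: The trivalent iodine reagent adds to C3 of the C3=C4 alkene on the face opposite the two cis aryl groups while methanol adds to benzylic C4, giving adduct 23; the phenyl-λ3-iodanyl group then leaves as iodobenzene as the fused arene carbon C4a shifts from C4 to C3, and the oxocarbenium ion left at C4 is trapped by methanol as the dimethyl acetal. The closest known reaction type is the oxidative ring contraction of 1,2-dihydronaphthalenes to 1-indanyl acetals by hydroxy(tosyloxy)iodobenzene in methanol, a semipinacol-type rearrangement. The five-membered ring closes by contraction, that is by a 1,2-aryl shift through a bridged, phenonium-like transition state in which C4a bonds to C3 as the C3–I bond breaks, not by an end-to-end cyclization. The new stereocenter (C3 of 24) is set by inversion at the iodine-bearing carbon, so that the aryl groups at C1 and C2, which direct the iodane to the opposite face, place the acetal carbon trans to the C2 aryl. The step needs alkene-over-arene chemoselectivity, secured by the absence of free phenols and the methanol-moderated reagent at 0 °C, and aryl shift over solvolysis, secured by the peri methoxy group at C8, which holds the C1 aryl pseudoaxial and hence the C3–I bond pseudoequatorial and antiperiplanar to the C4–C4a bond.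

**Step 18**
Reactants: 24 indane dimethyl acetal
Product: 25 (1R,2R,3S)-5,7-dimethoxy-1-(4-methoxyphenyl)-2-Ar*-indane-3-carbaldehyde
Conditions: pyridinium p-toluenesulfonate (cat.), acetone/H2O, 50 °C
Reagents that add atoms: water, O
Why: Mild acid hydrolysis of the dimethyl acetal; the formyl group stays trans to the neighbouring aryl group, which is also the more stable arrangement, so enolization should not degrade the centre.

**Step 19**
Reactants: 25 aldehyde; 26 (4-methoxyphenyl)magnesium bromide
Product: 27 3-[hydroxy(4-methoxyphenyl)methyl] analogue of 24, (1R,2R,3S), both carbinol epimers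
Conditions: THF, −78 → 0 °C; aq. NH4Cl
Reagents that add atoms: (4-methoxyphenyl)magnesium bromide (26), COc1ccc([Mg]Br)cc1
Why: Grignard addition to the aldehyde at low temperature to outrun enolization; both carbinol epimers are acceptable because this centre is ionized in step 20.

**Step 20**
Reactants: 27 secondary alcohol
Product: 28 octa-O-methyl derivative of the target
Conditions: BF3·OEt2 (0.5 equiv), CH2Cl2 (0.002 M), −40 → 0 °C
Reagents that add atoms: none
Why: Intramolecular Friedel–Crafts alkylation in which the 4-methoxybenzyl-type cation attacks the 3,5-dimethoxyphenyl ring at a carbon ortho and para to its methoxy groups and closes the eight-membered ring (the competing five-membered closure onto the benzofuran arene would be trans-fused and strained); the new methine is expected to form by attack on the cation face that leaves the 4-methoxyphenyl group outside the fold, and the reversible conditions should favour this more stable epimer.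

**Step 21**
Reactants: 28 octa-O-methyl derivative of the target
Product: 29 target
Conditions: BBr3 (24 equiv), CH2Cl2, −78 °C → rt; MeOH, H2O
Reagents that add atoms: none
Why: Lewis acid cleavage of all eight aryl methyl ethers with BBr3; the only centre that can ionize, C2 of the dihydrobenzofuran, is already in its stable trans arrangement.

**Compound list**

1 | 2-bromo-4,6-dimethoxybenzaldehyde | COc1cc(Br)c(C=O)c(OC)c1 | starting material
2 | 2-bromo-6-hydroxy-4-methoxybenzaldehyde | COc1cc(O)c(C=O)c(Br)c1 | intermediate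
3 | 4-methoxybenzyl chloride | COc1ccc(CCl)cc1 | starting material
4 | 2-bromo-4-methoxy-6-[(4-methoxybenzyl)oxy]benzaldehyde | COc1ccc(COc2cc(OC)cc(Br)c2C=O)cc1 | intermediate
5 | (3,5-dimethoxyphenyl)magnesium bromide | COc1cc(OC)cc([Mg]Br)c1 | starting material
6 | rac-{2-bromo-4-methoxy-6-[(4-methoxybenzyl)oxy]phenyl}(3,5-dimethoxyphenyl)methanol | COc1ccc(COc2cc(OC)cc(Br)c2C(O)c2cc(OC)cc(OC)c2)cc1 | intermediate
7 | {2-bromo-4-methoxy-6-[(4-methoxybenzyl)oxy]phenyl}(3,5-dimethoxyphenyl)methanone | COc1ccc(COc2cc(OC)cc(Br)c2C(=O)c2cc(OC)cc(OC)c2)cc1 | intermediate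
8 | hydrazone of 7 (E/Z mixture) | COc1ccc(COc2cc(OC)cc(Br)c2C(=NN)c2cc(OC)cc(OC)c2)cc1 | intermediate
9 | diaryldiazomethane from 8 | COc1ccc(COc2cc(OC)cc(Br)c2C(=[N+]=[N-])c2cc(OC)cc(OC)c2)cc1 | intermediate (not isolated)
10 | (2S,3R)-4-bromo-3-(3,5-dimethoxyphenyl)-6-methoxy-2-(4-methoxyphenyl)-2,3-dihydro-1-benzofuran (cis) | Brc1cc(OC)cc2O[C@H](c3ccc(OC)cc3)[C@H](c3cc(OC)cc(OC)c3)c12 | intermediate
11 | (2R,3R)-4-bromo-3-(3,5-dimethoxyphenyl)-6-methoxy-2-(4-methoxyphenyl)-2,3-dihydro-1-benzofuran (trans) | Brc1cc(OC)cc2O[C@@H](c3ccc(OC)cc3)[C@H](c3cc(OC)cc(OC)c3)c12 | intermediate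
12 | 5,7-dimethoxy-3,4-dihydronaphthalen-1(2H)-one | COc1cc(OC)c2CCCC(=O)c2c1 | starting material
13 | (1S)-5,7-dimethoxy-1,2,3,4-tetrahydronaphthalen-1-ol | O[C@H]1CCCc2c(OC)cc(OC)cc12 | intermediate
14 | triisopropyl{[(1S)-5,7-dimethoxy-1,2,3,4-tetrahydronaphthalen-1-yl]oxy}silane | CC(C)[Si](C(C)C)(C(C)C)O[C@H]1CCCc2c(OC)cc(OC)cc12 | intermediate
15 | (4S)-6,8-dimethoxy-4-[(triisopropylsilyl)oxy]-3,4-dihydronaphthalen-1(2H)-one | CC(C)[Si](C(C)C)(C(C)C)O[C@H]1CCC(=O)c2c(OC)cc(OC)cc12 | intermediate
16 | (4S)-2-Ar*-6,8-dimethoxy-4-[(triisopropylsilyl)oxy]-3,4-dihydronaphthalen-1(2H)-one (both C2 epimers) | CC(C)[Si](C(C)C)(C(C)C)O[C@H]1CC(c3cc(OC)cc4O[C@@H](c5ccc(OC)cc5)[C@H](c5cc(OC)cc(OC)c5)c34)C(=O)c2c(OC)cc(OC)cc12 | intermediate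
17 | (4S)-6,8-dimethoxy-2-Ar*-4-[(triisopropylsilyl)oxy]-3,4-dihydronaphthalen-1-yl trifluoromethanesulfonate | CC(C)[Si](C(C)C)(C(C)C)O[C@H]1CC(c3cc(OC)cc4O[C@@H](c5ccc(OC)cc5)[C@H](c5cc(OC)cc(OC)c5)c34)=C(OS(=O)(=O)C(F)(F)F)c2c(OC)cc(OC)cc12 | intermediate
18 | 4-methoxyphenylboronic acid | COc1ccc(B(O)O)cc1 | starting material
19 | {[(1S)-5,7-dimethoxy-4-(4-methoxyphenyl)-3-Ar*-1,2-dihydronaphthalen-1-yl]oxy}triisopropylsilane | CC(C)[Si](C(C)C)(C(C)C)O[C@H]1CC(c3cc(OC)cc4O[C@@H](c5ccc(OC)cc5)[C@H](c5cc(OC)cc(OC)c5)c34)=C(c3ccc(OC)cc3)c2c(OC)cc(OC)cc12 | intermediate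
20 | (1S)-5,7-dimethoxy-4-(4-methoxyphenyl)-3-Ar*-1,2-dihydronaphthalen-1-ol | O[C@H]1CC(c3cc(OC)cc4O[C@@H](c5ccc(OC)cc5)[C@H](c5cc(OC)cc(OC)c5)c34)=C(c3ccc(OC)cc3)c2c(OC)cc(OC)cc12 | intermediate
21 | (1S,3S,4R)-5,7-dimethoxy-4-(4-methoxyphenyl)-3-Ar*-1,2,3,4-tetrahydronaphthalen-1-ol | COc1ccc([C@@H]2c3c(OC)cc(OC)cc3[C@@H](O)C[C@@H]2c2cc(OC)cc3O[C@@H](c4ccc(OC)cc4)[C@H](c4cc(OC)cc(OC)c4)c23)cc1 | intermediate
22 | (1R,2S)-6,8-dimethoxy-1-(4-methoxyphenyl)-2-Ar*-1,2-dihydronaphthalene (cis) | COc1ccc([C@@H]2c3c(OC)cc(OC)cc3C=C[C@@H]2c2cc(OC)cc3O[C@@H](c4ccc(OC)cc4)[C@H](c4cc(OC)cc(OC)c4)c23)cc1 | intermediate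
23 | trans-methoxy-λ3-iodane adduct of 22 (iodane on C3 anti to the aryl groups, methoxy on C4) | COc1ccc([C@@H]2c3c(OC)cc(OC)cc3[C@H](OC)[C@@H]([I](c3ccccc3)OS(=O)(=O)c3ccc(C)cc3)[C@@H]2c2cc(OC)cc3O[C@@H](c4ccc(OC)cc4)[C@H](c4cc(OC)cc(OC)c4)c23)cc1 | intermediate (not isolated)
24 | (1R,2R,3S)-3-(dimethoxymethyl)-5,7-dimethoxy-1-(4-methoxyphenyl)-2-Ar*-indane | COc1ccc([C@@H]2c3c(OC)cc(OC)cc3[C@@H](C(OC)OC)[C@@H]2c2cc(OC)cc3O[C@@H](c4ccc(OC)cc4)[C@H](c4cc(OC)cc(OC)c4)c23)cc1 | intermediate
25 | (1R,2R,3S)-5,7-dimethoxy-1-(4-methoxyphenyl)-2-Ar*-indane-3-carbaldehyde | COc1ccc([C@@H]2c3c(OC)cc(OC)cc3[C@@H](C=O)[C@@H]2c2cc(OC)cc3O[C@@H](c4ccc(OC)cc4)[C@H](c4cc(OC)cc(OC)c4)c23)cc1 | intermediate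
26 | (4-methoxyphenyl)magnesium bromide | COc1ccc([Mg]Br)cc1 | starting material
27 | 3-[hydroxy(4-methoxyphenyl)methyl] analogue of 24, (1R,2R,3S), both carbinol epimers | COc1ccc([C@@H]2c3c(OC)cc(OC)cc3[C@@H](C(O)c3ccc(OC)cc3)[C@@H]2c2cc(OC)cc3O[C@@H](c4ccc(OC)cc4)[C@H](c4cc(OC)cc(OC)c4)c23)cc1 | intermediate
28 | octa-O-methyl derivative of the target | COc1ccc([C@@H]2c3c(OC)cc(OC)cc3[C@H]3[C@H](c4ccc(OC)cc4)c4c(OC)cc(OC)cc4[C@@H]4c5c(cc(OC)cc5[C@H]23)O[C@H]4c2ccc(OC)cc2)cc1 | intermediate
29 | target | Oc1ccc([C@@H]2c3c(O)cc(O)cc3[C@H]3[C@H](c4ccc(O)cc4)c4c(O)cc(O)cc4[C@@H]4c5c(cc(O)cc5[C@H]23)O[C@H]4c2ccc(O)cc2)cc1 | target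

**Step count**

Total: 21 steps. Longest linear sequence: 18 steps (steps 1–7, then 11–21); the tetralone branch (steps 8–10) joins at step 11.

**Steps most likely to fail**

1. Step 15. The catalyst may not turn over at the congested tetrasubstituted diaryl alkene, or the acidic iridium hydride may dehydrate the benzylic alcohol so that the ring aromatizes. Fallback: facial control is moved from the hydroxyl group to a chiral catalyst and the alcohol stays protected. Silyl ether 19 is hydrogenated with [Ir(cod)(tBu-PHOX)][B(C6H3(CF3)2)4] (ligand enantiomer chosen for the required face; H2 80 bar, CH2Cl2) to give the (1S,3S,4R) triisopropylsilyl ether of 21 F1. Bu4NF in THF then returns the route to 21.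

2. Step 17. The iodane may attack the dimethoxyarenes instead of the alkene, or methanol may capture the adduct (1,2-dimethoxylation) before the aryl shift. Fallback: the same aryl shift is run in two stages from 22. N-Iodosuccinimide in MeOH at −20 °C adds iodine to C3 anti to the aryl groups and methanol to C4, giving the (1R,2S,3S,4S) trans-3-iodo-4-methoxy tetralin F2. AgOTf in MeOH/HC(OMe)3 at 0 °C then removes iodide, and the silver-assisted semipinacol shift with acetal formation leads to 24.

3. Step 20. The cation may close on the wrong face and give the epimeric methine, alkylate another molecule, or the dihydrobenzofuran may open reversibly and drain material. Fallback: the ring is closed first and the aryl group added second, starting from aldehyde 25. BF3·OEt2 in dilute CH2Cl2 effects intramolecular hydroxyalkylation of the 3,5-dimethoxyphenyl ring to the eight-membered cyclic benzylic alcohol F3 (both carbinol epimers). F3 is then ionized with BF3·OEt2 in the presence of anisole (10 equiv), whose para position attacks the cyclic cation from its open face to give 28.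

**Further compounds**

F1 | step 15 | triisopropylsilyl ether of 21, (1S,3S,4R) | COc1ccc([C@@H]2c3c(OC)cc(OC)cc3[C@@H](O[Si](C(C)C)(C(C)C)C(C)C)C[C@@H]2c2cc(OC)cc3O[C@@H](c4ccc(OC)cc4)[C@H](c4cc(OC)cc(OC)c4)c23)cc1
F2 | step 17 | (1R,2S,3S,4S)-3-iodo-4,6,8-trimethoxy-1-(4-methoxyphenyl)-2-Ar*-1,2,3,4-tetrahydronaphthalene | COc1ccc([C@@H]2c3c(OC)cc(OC)cc3[C@H](OC)[C@@H](I)[C@@H]2c2cc(OC)cc3O[C@@H](c4ccc(OC)cc4)[C@H](c4cc(OC)cc(OC)c4)c23)cc1
F3 | step 20 | analogue of 28 with OH in place of the 4-methoxyphenyl group on the eight-membered ring (both carbinol epimers) | COc1ccc([C@@H]2c3c(OC)cc(OC)cc3[C@H]3C(O)c4c(OC)cc(OC)cc4[C@@H]4c5c(cc(OC)cc5[C@H]23)O[C@H]4c2ccc(OC)cc2)cc1
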